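## Retrosynthetic overview
1. The target comes from a butane-2,3-diacetal (BDA)-protected spiro-bis-lactone methyl ester by O-methyl cleavage and acetal hydrolysis. No ring is made or broken after the key step.
2. The key cut removes the C5–C9 bond and both lactone acyl–O bonds (O7–C6 and O1–C2) in one operation. This gives chiral LiCH2–CH(OLi)R and a non-enolisable α-keto triester carried on a tartrate dioxane.
3. Order of events in the flask: the C–C bond forms first, then the O7 lactone (secondary alkoxide on the geminal ester), then the O1 lactone (tertiary alkoxide on the C3 ester).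
4. The keto triester comes from the enolate of BDA-protected dimethyl L-tartrate and dimethyl oxalate. C3 comes from the chiral pool and C4 is set by equatorial acylation.
5. The organolithium comes from the (R)-epoxide, made by hydrolytic kinetic resolution of the epoxide from undec-10-enal and a sulfonium ylide. This sets C8.

Assumption: the SMILES is taken as authoritative. It decodes to (3R,4R,5S,8R)-8-(dec-9-en-1-yl)-3,4-dihydroxy-2,6-dioxo-1,7-dioxaspiro[4.4]nonane-4-carboxylic acid, and these locants are used below.

## Route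

Step 1
Reactants: 1 dimethyl L-tartrate
Product: 2 BDA-protected dimethyl L-tartrate [dimethyl (2R,3R,5R,6R)-5,6-dimethoxy-5,6-dimethyl-1,4-dioxane-2,3-dicarboxylate; both esters equatorial and both OMe axial]
Conditions: butane-2,3-dione (1.2 equiv), HC(OMe)3 (3 equiv), CSA (10 mol %), MeOH, reflux, 16 h
Reagents that add atoms: butane-2,3-dione CC(=O)C(C)=O; trimethyl orthoformate COC(OC)OC
Why: In this acid-catalysed trans-ketalisation (butane-2,3-diacetal protection) the trans-diol closes a chair 1,4-dioxane whose two new acetal centres are fixed as (R,R) by the double anomeric effect, while the tartrate centres are untouched.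

Step 2
Reactants: 2 BDA-protected dimethyl L-tartrate; 3 dimethyl oxalate
Product: 5 dimethyl (2R,3R,5R,6R)-5,6-dimethoxy-2-(2-methoxy-2-oxoacetyl)-5,6-dimethyl-1,4-dioxane-2,3-dicarboxylate (oxalyl equatorial; C2 ester axial), via lithium enolate 4 (not isolated)
Conditions: LDA (commercial solution, 1.05 equiv), THF, −78 °C, 30 min; cannulate into 3 (3 equiv), THF, −78 °C, 1 h; AcOH, −78 °C; dry by toluene azeotrope
Reagents that add atoms: none
Why: In this crossed Claisen acylation of an exocyclic ester enolate (whose ring C–O bond is misaligned for β-elimination), the axial OMe at C6 shields the axial face, so the oxalyl group enters equatorially and anti to the C3 ester, which pushes the C2 ester axial and sets the quaternary carbinol carbon (2R, C4 of the target), and the cold acid quench prevents retro-Claisen cleavage by methoxide.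

Step 3
Reactants: 6 undec-10-enal
Product: 7 rac-2-(dec-9-en-1-yl)oxirane
Conditions: Me3S+ I− (1.3 equiv), NaH (1.3 equiv), DMSO–THF, 0 °C → rt, 2 h
Reagents that add atoms: trimethylsulfonium iodide C[S+](C)C.[I-]
Why: In this Corey–Chaykovsky methylene transfer the sulfonium ylide adds to the aldehyde faster than it enolises it, the betaine closes to the racemic terminal epoxide, and the isolated alkene is inert.

Step 4
Reactants: 7 rac-2-(dec-9-en-1-yl)oxirane
Product: 8 (R)-2-(dec-9-en-1-yl)oxirane
Conditions: (R,R)-Co(salen) (0.5 mol %), AcOH (2 mol %), air; H2O (0.55 equiv), minimal THF, 0 °C → rt, 16 h; chromatography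
Reagents that add atoms: none
Why: In this Jacobsen hydrolytic kinetic resolution the (R,R)-catalyst hydrolyses the (S)-epoxide of simple alkyl oxiranes much faster, leaving (R)-8 in >99 % ee and thereby fixing C8 of the target.

Step 5 (key step)
Reactants: 8 (R)-2-(dec-9-en-1-yl)oxirane; 5 α-keto triester
Product: 11 methyl (3R,4R,5S,8R)-8-(dec-9-en-1-yl)-3,4-O-[(2R,3R)-2,3-dimethoxybutane-2,3-diyl]-2,6-dioxo-1,7-dioxaspiro[4.4]nonane-4-carboxylate (dioxane trans-fused to the O1 lactone), via β-oxido organolithium 9 (not isolated), via open-chain dilithium dialkoxide 10 (not isolated)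
Conditions: 8 (1.15 equiv), LiDBB (2.0 equiv per 8, added until the green colour just persists), THF, −78 °C, 10 min; cannulate into 5 precomplexed with MgBr2·OEt2 (1.5 equiv), CH2Cl2–THF, −78 °C, 1 h; → 0 °C, 1 h; AcOH
Reagents that add atoms: none
Why: Proposed new method: reductive lithiation of the terminal epoxide cleaves the primary C–O bond and gives LiCH2–CH(OLi)R 9 with its stereocentre untouched (stable to Li2O loss at −78 °C), and its carbanion adds to the only ketone of 5, which is held as a Mg(II) β-keto-ester chelate with the axial C2 ester so that the face next to ring O1 is open and the other is blocked by the equatorial C3 ester, setting the spiro carbon as (S); the secondary alkoxide of 10 then closes on the geminal CO2Me (5-exo-trig, O7 lactone) and the tertiary alkoxide closes on the gauche equatorial C3 CO2Me (trans-fused O1 lactone), which traps the adduct before retro-aldol; the closest known reaction types are the addition of epoxide-derived β-oxido organolithiums to ketones to give 1,3-diols, chelation-controlled organomagnesium addition to α-keto esters, and alkoxide-triggered lactonisation of γ-hydroxy esters.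

Step 6
Reactants: 11 BDA-protected methyl ester of the target
Product: 12 BDA-protected target (free C4 carboxylic acid)
Conditions: LiI (10 equiv), pyridine, reflux, 6–12 h; 1 M HCl work-up
Reagents that add atoms: none
Why: In this nucleophilic SN2 ester dealkylation iodide attacks the unhindered O-methyl carbon and ignores the congestion at the acyl carbon, the lactone O-alkyl carbons (secondary and tertiary) react far more slowly, no free β-hydroxyl is present for retro-aldol, and the ester is not of the malonate type so no Krapcho decarboxylation occurs.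

Step 7
Reactants: 12 BDA-protected target
Product: 13 target, (3R,4R,5S,8R)-8-(dec-9-en-1-yl)-3,4-dihydroxy-2,6-dioxo-1,7-dioxaspiro[4.4]nonane-4-carboxylic acid
Conditions: TFA–H2O 9:1, 0 °C → rt, 30 min; evaporate; reverse-phase chromatography
Reagents that add atoms: none
Why: Acid hydrolysis of the butane-2,3-diacetal breaks only acetal C–O bonds, so the C3 and C4 oxygens and configurations are retained, both γ-lactones are stable in acid, and the short contact time in wet TFA spares the terminal alkene.

## Compound list
1 | dimethyl L-tartrate, dimethyl (2R,3R)-2,3-dihydroxybutanedioate | COC(=O)[C@H](O)[C@@H](O)C(=O)OC | starting material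
2 | dimethyl (2R,3R,5R,6R)-5,6-dimethoxy-5,6-dimethyl-1,4-dioxane-2,3-dicarboxylate | COC(=O)[C@@H]1O[C@@](C)(OC)[C@](C)(OC)O[C@H]1C(=O)OC | intermediate
3 | dimethyl oxalate | COC(=O)C(=O)OC | starting material
4 | lithium enolate of 2 (exocyclic ketene acetal at C2, geometry undefined) | COC(O[Li])=C1O[C@@](C)(OC)[C@](C)(OC)O[C@H]1C(=O)OC | intermediate
5 | dimethyl (2R,3R,5R,6R)-5,6-dimethoxy-2-(2-methoxy-2-oxoacetyl)-5,6-dimethyl-1,4-dioxane-2,3-dicarboxylate | COC(=O)C(=O)[C@]1(C(=O)OC)O[C@@](C)(OC)[C@](C)(OC)O[C@H]1C(=O)OC | intermediate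
6 | undec-10-enal | C=CCCCCCCCCC=O | starting material
7 | rac-2-(dec-9-en-1-yl)oxirane | C=CCCCCCCCCC1CO1 | intermediate
8 | (R)-2-(dec-9-en-1-yl)oxirane | C=CCCCCCCCC[C@@H]1CO1 | intermediate
9 | lithium (S)-1-lithiododec-11-en-2-olate (same spatial arrangement as 8; the descriptor changes only through CIP priority) | C=CCCCCCCCC[C@@H](O[Li])C[Li] | intermediate
10 | dilithium dialkoxide of dimethyl (2R,3R,5R,6R)-2-[(2S,4R)-2,4-dihydroxy-1-methoxy-1-oxotetradec-13-en-2-yl]-5,6-dimethoxy-5,6-dimethyl-1,4-dioxane-2,3-dicarboxylate | C=CCCCCCCCC[C@@H](O[Li])C[C@@](O[Li])(C(=O)OC)[C@]1(C(=O)OC)O[C@@](C)(OC)[C@](C)(OC)O[C@H]1C(=O)OC | intermediate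
11 | BDA-protected methyl ester of the target (3R,4R,5S,8R; acetal carbons R,R) | C=CCCCCCCCC[C@@H]1C[C@@]2(OC(=O)[C@@H]3O[C@@](C)(OC)[C@](C)(OC)O[C@@]23C(=O)OC)C(=O)O1 | intermediate
12 | BDA-protected target, free acid | C=CCCCCCCCC[C@@H]1C[C@@]2(OC(=O)[C@@H]3O[C@@](C)(OC)[C@](C)(OC)O[C@@]23C(=O)O)C(=O)O1 | intermediate
13 | (3R,4R,5S,8R)-8-(dec-9-en-1-yl)-3,4-dihydroxy-2,6-dioxo-1,7-dioxaspiro[4.4]nonane-4-carboxylic acid | C=CCCCCCCCC[C@@H]1C[C@@]2(OC(=O)[C@H](O)[C@]2(O)C(=O)O)C(=O)O1 | target

## Step count and risks
Total steps: 7. Longest linear sequence: 5 steps (1→2→5→11→12→13, or 6→7→8→11→12→13).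

**Most likely to fail, first: step 5.**
- Risks: loss of Li2O from 9, attack at the oxalyl ester instead of the ketone, the wrong ketone face, retro-aldol of 10, or C3 epimerisation by methoxide.
- The fallback sets out from 5 and 6 and comes back at 11. It replaces the organolithium by an aldol reaction and sets C8 by 1,3-induction.
- Compound 6 with MeMgBr gives racemic dodec-11-en-2-ol F1. Dess–Martin oxidation of this gives dodec-11-en-2-one F2.
- The kinetic lithium enolate of the ketone (LDA, −78 °C) is added to the MgBr2 chelate of 5 and quenched at −78 °C. This gives the tertiary aldol, dimethyl (2R,3R,5R,6R)-2-[(2S)-2-hydroxy-1-methoxy-1,4-dioxotetradec-13-en-2-yl]-5,6-dimethoxy-5,6-dimethyl-1,4-dioxane-2,3-dicarboxylate F3.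
- Evans–Saksena reduction (Me4NBH(OAc)3, MeCN–AcOH, −20 °C) delivers hydride from the tertiary hydroxyl with the dioxane substituent equatorial. This gives the 1,3-anti (2S,4R)-diol F4.
- Catalytic CSA in toluene then closes both lactones to give 11.

**Second: step 2.**
- Risks: O-acylation, a second addition to the very electrophilic product, or retro-Claisen cleavage.
- The fallback sets out from 2 and comes back at 5.
- Enolate 4 undergoes an aldol addition to freshly cracked methyl glyoxylate at −78 °C, with the same equatorial approach. This gives the secondary alcohol, dimethyl (2S,3R,5R,6R)-2-(1-hydroxy-2-methoxy-2-oxoethyl)-5,6-dimethoxy-5,6-dimethyl-1,4-dioxane-2,3-dicarboxylate F5, as a carbinol mixture that does not matter.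
- Dess–Martin oxidation converts it to 5.

**Third: step 6.**
- Risks: a sluggish dealkylation, or iodide opening the lactone at C8.
- The fallback sets out from 2 and comes back at 12. It carries the C4 carboxyl as an allyl ester that is removed under neutral Pd(0) conditions.
- Ti(OiPr)4-catalysed transesterification of 2 in allyl alcohol gives the diallyl BDA-tartrate F6.
- LDA and 3, as in step 2, give the diallyl α-keto triester F7.
- The cascade of step 5 with 9 gives the BDA-protected allyl ester F8.
- Pd(PPh3)4 and morpholine in THF at rt give 12.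

## Further compounds
F1 | step 5 | dodec-11-en-2-ol (racemic) | C=CCCCCCCCCC(C)O
F2 | step 5 | dodec-11-en-2-one | C=CCCCCCCCCC(C)=O
F3 | step 5 | dimethyl (2R,3R,5R,6R)-2-[(2S)-2-hydroxy-1-methoxy-1,4-dioxotetradec-13-en-2-yl]-5,6-dimethoxy-5,6-dimethyl-1,4-dioxane-2,3-dicarboxylate | C=CCCCCCCCCC(=O)C[C@@](O)(C(=O)OC)[C@]1(C(=O)OC)O[C@@](C)(OC)[C@](C)(OC)O[C@H]1C(=O)OC
F4 | step 5 | dimethyl (2R,3R,5R,6R)-2-[(2S,4R)-2,4-dihydroxy-1-methoxy-1-oxotetradec-13-en-2-yl]-5,6-dimethoxy-5,6-dimethyl-1,4-dioxane-2,3-dicarboxylate | C=CCCCCCCCC[C@@H](O)C[C@@](O)(C(=O)OC)[C@]1(C(=O)OC)O[C@@](C)(OC)[C@](C)(OC)O[C@H]1C(=O)OC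
F5 | step 2 | dimethyl (2S,3R,5R,6R)-2-(1-hydroxy-2-methoxy-2-oxoethyl)-5,6-dimethoxy-5,6-dimethyl-1,4-dioxane-2,3-dicarboxylate (carbinol epimers) | COC(=O)C(O)[C@]1(C(=O)OC)O[C@@](C)(OC)[C@](C)(OC)O[C@H]1C(=O)OC
F6 | step 6 | diallyl (2R,3R,5R,6R)-5,6-dimethoxy-5,6-dimethyl-1,4-dioxane-2,3-dicarboxylate | C=CCOC(=O)[C@@H]1O[C@@](C)(OC)[C@](C)(OC)O[C@H]1C(=O)OCC=C
F7 | step 6 | diallyl (2R,3R,5R,6R)-5,6-dimethoxy-2-(2-methoxy-2-oxoacetyl)-5,6-dimethyl-1,4-dioxane-2,3-dicarboxylate | COC(=O)C(=O)[C@]1(C(=O)OCC=C)O[C@@](C)(OC)[C@](C)(OC)O[C@H]1C(=O)OCC=C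
F8 | step 6 | BDA-protected allyl ester of the target | C=CCCCCCCCC[C@@H]1C[C@@]2(OC(=O)[C@@H]3O[C@@](C)(OC)[C@](C)(OC)O[C@@]23C(=O)OCC=C)C(=O)O1
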